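**Plan**

- Retrosynthesis: the C6 acetate, C15 ketone and C11 alcohol are adjusted last. Ring D is cut at C13–C16 (vinyl radical onto a C11 enone). Ring C and the δ-lactone are cut together at C8–C9 and C13–C14 (Diels–Alder across the C20–O–C7 ester). Ring A and the five-membered oxygen ring are cut together at C1–C10 and C4–C5.
- Enabling feature: ring A carries four contiguous stereocentres (C1, C10, C5, C4; C10 and C4 quaternary), and C4 and C5 are already bridged by C19–O–C6 of the five-membered acetal ring. At the lactone level this bridge is an ester tether between a dienol and a maleate.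
- Forward order: (2Z,4E)-dienol + 2-allylmaleic anhydride → hydrogen maleate → ring A with γ-lactone → C20 and C6 adjusted, allyl → vinyl ketone → ring C with δ-lactone → ring D → C6 acetate, C11 alcohol, C15 enone.
- Stereochemistry: C1, C4, C5, C10 relative from the three alkene geometries and the cis-fused tether ring. Absolute from a (1S)-camphanoyl group on the diene oxygen, which makes the two cycloadducts separable diastereomers. C8 and C9 from C10 in the second cycloaddition, C13 from the bridge, C11 from hydride delivery, C6 from acetylation on the convex face.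

Key step: step 10

Remarks: atoms are numbered as in the ent-kaurane skeleton of the target (C1–C20). Assumption: no facial bias from the camphanoyl group is relied on; the two diastereomeric cycloadducts of step 10 are taken to be separable and the one drawn is carried on. Compounds 23–31 and 38–43 are C6 epimer mixtures and 46 a C15 epimer mixture (these centres are left undefined in their SMILES).

Step 1
Reactants: 1 propargyl alcohol
Product: 3 (Z)-3-iodo-2-methylprop-2-en-1-ol, via cyclic alkenylmagnesium alkoxide 2 (not isolated)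
Conditions: MeMgBr (2.5 equiv), CuI (10 mol %), THF, −10 °C → rt; then I2, −78 → 0 °C
Reagents that add atoms: methylmagnesium bromide C[Mg]Br; iodine II
Why: Copper-catalysed anti-carbomagnesiation of the propargylic alkoxide puts methyl on the carbon next to CH2O and magnesium cis to CH2O in a five-membered chelate, and iodinolysis with retention then gives the (Z)-iodide.

Step 2
Reactants: 3 (Z)-3-iodo-2-methylprop-2-en-1-ol
Product: 4 (Z)-1-(tert-butyldimethylsilyloxy)-3-iodo-2-methylprop-2-ene
Conditions: TBSCl, imidazole, DMF, rt
Reagents that add atoms: tert-butyldimethylsilyl chloride CC(C)(C)[Si](C)(C)Cl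
Why: Silyl ether protection of the primary allylic alcohol keeps it out of the organometallic and copper–oxygen steps that follow.

Step 3
Reactants: 4 silyl ether of the (Z)-iodide; 5 ethynylmagnesium bromide
Product: 6 (Z)-5-(tert-butyldimethylsilyloxy)-4-methylpent-3-en-1-yne
Conditions: 5, ZnBr2, THF, 0 °C; then 4, Pd(PPh3)4 (5 mol %), rt
Reagents that add atoms: none
Why: Negishi coupling of the alkenyl iodide with ethynylzinc bromide under zerovalent palladium keeps the (Z) geometry and delivers the terminal enyne in one operation.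

Step 4
Reactants: 6 (Z)-enyne
Product: 8 potassium (1E,3Z)-[5-(tert-butyldimethylsilyloxy)-4-methylpenta-1,3-dienyl]trifluoroborate, via pinacol dienylboronate 7 (not isolated)
Conditions: pinacolborane, Cp2Zr(H)Cl (5 mol %), Et3N (10 mol %), CH2Cl2, rt; then KHF2, MeOH/H2O, rt
Reagents that add atoms: pinacolborane CC1(C)OBOC1(C)C; potassium hydrogen difluoride [K+].F[H-]F
Why: Zirconocene-hydride-catalysed hydroboration adds H and B syn and anti-Markovnikov to the terminal alkyne only, which fixes the new C1=C2 bond as (E), and KHF2 converts the boronate into the air-stable trifluoroborate used for C–O coupling.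

Step 5
Reactants: 8 dienyltrifluoroborate; 9 (1S)-(−)-camphanic acid
Product: 10 (1E,3Z)-5-(tert-butyldimethylsilyloxy)-4-methylpenta-1,3-dienyl (1S)-camphanate
Conditions: CuBr (10 mol %), DMAP (20 mol %), 4 Å MS, O2 (1 atm), MeCN, 60 °C
Reagents that add atoms: none
Why: Chan–Lam–Evans-type copper-catalysed aerobic coupling of an alkenyltrifluoroborate with a carboxylic acid forms the enol ester C–O bond with retention of alkene geometry, so the (1E,3Z)-dienyl ester is obtained, whereas ruthenium-catalysed anti-Markovnikov addition of the acid to enyne 6 would give the unwanted (1Z) ester.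

Step 6
Reactants: 10 silylated dienyl camphanate
Product: 11 (1E,3Z)-5-hydroxy-4-methylpenta-1,3-dienyl (1S)-camphanate
Conditions: HF·pyridine, pyridine, THF, 0 °C
Reagents that add atoms: none
Why: Pyridine-buffered HF·pyridine removes the primary silyl ether (fluoride desilylation) and leaves the hindered enol ester and the diene untouched.

Step 7
Reactants: 12 di-tert-butyl acetylenedicarboxylate; 13 allylmagnesium bromide
Product: 15 di-tert-butyl 2-allylmaleate, via alkenylcopper adduct 14 (not isolated)
Conditions: 13, CuBr·SMe2 (1.1 equiv), THF, −78 °C; then 12, −78 °C; NH4Cl/MeOH, −78 °C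
Reagents that add atoms: none
Why: Syn-carbocupration of the acetylenedicarboxylate by allylcopper and protonation of the alkenylcopper with retention at −78 °C give the cis diester (maleate) and not the fumarate.

Step 8
Reactants: 15 di-tert-butyl 2-allylmaleate
Product: 17 2-allylmaleic anhydride, via 2-allylmaleic acid 16 (not isolated)
Conditions: CF3CO2H, CH2Cl2, rt; then (CF3CO)2O, 0 °C → rt
Reagents that add atoms: none
Why: Acidolysis of the two tert-butyl esters and dehydration of the cis diacid close the anhydride without any base, which the doubly allylic CH2 group would not survive.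

Step 9
Reactants: 11 dienol camphanate; 17 2-allylmaleic anhydride
Product: 18 hydrogen maleate: (2Z,4E)-2-methyl-5-[(1S)-camphanoyloxy]penta-2,4-dienyl ester at the future C6 carboxyl of 2-allylmaleic acid with the free acid on the allyl-bearing carbon
Conditions: toluene, 50 °C (no base)
Reagents that add atoms: none
Why: Uncatalysed alcoholysis of the unsymmetrical anhydride takes place at the less hindered carbonyl, the one on the CH= carbon (future C6), so the free acid remains on the allyl-bearing carbon (future C20) and no base touches the doubly allylic CH2.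

Step 10
Reactants: 18 hydrogen maleate
Product: 19 ring A cycloadduct acid (cyclohexene cis-fused at C4–C5 to the C19–O–C6 γ-lactone; C10 bears allyl and CO2H; C1 bears the camphanoyloxy group)
Conditions: toluene (0.01 M), BHT, 100 °C; then chromatography or crystallisation to remove the other diastereomer
Reagents that add atoms: none
Why: This is a concerted but asynchronous thermal [4+2] cycloaddition in which the electron-rich 1-acyloxydiene (nucleophilic at C4) meets the doubly activated alkene of the hydrogen maleate, whose internal hydrogen bond between CO2H and the ester carbonyl lowers the acceptor orbital; the closest known reaction type is the ester-tethered intramolecular Diels–Alder reaction of dienyl maleates and hydrogen maleates, together with Diels–Alder reactions of 1-acyloxydienes. Ring A closes by the cycloaddition itself (six-membered, both new bonds), and the γ-lactone closes as the tether ring when C4–C5 forms (five-membered, tether on the inside position of C4), so it can only be cis-fused. At C4 and C1 the methyl and camphanoyloxy groups both sit outside on the (2Z,4E)-diene and end cis; at C5 and C10 the inside tether reaches C5 only through the exo side, so C6 and the cis-disposed C20 carboxyl are exo and allyl is endo, which puts C20 cis to C6 and C19 and trans to the C1 oxygen. The absolute sense is not controlled in the transition state: the (1S)-camphanoyl group turns the two mirror-image modes into diastereomers, and the one drawn is separated. The step needs cycloaddition to outrun the [1,5]-hydrogen shift open to (Z)-dienes and the reversion to 17 and 11; the double activation, the hydrogen bond and the three-atom tether should allow reaction near 100 °C, and any ester formed at the other anhydride carbonyl would have to join C4 to the allyl-bearing carbon and should cyclise far more slowly.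

Step 11
Reactants: 19 cycloadduct acid
Product: 21 C20 primary alcohol (CH2OH on C10), via acid chloride 20 (not isolated)
Conditions: (COCl)2, DMF (cat.), CH2Cl2, 0 °C → rt; then NaBH4, THF/DMF, −20 → 0 °C, AcOH quench
Reagents that add atoms: none
Why: An acyl chloride is reduced by NaBH4 much faster than lactones, esters or alkenes (chemoselective reduction through the acid chloride), so only C20 reaches the alcohol level, and the cold work-up keeps the new alkoxide from attacking the neighbouring C6 lactone.

Step 12
Reactants: 21 C20 alcohol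
Product: 22 C20 tert-butyldimethylsilyl ether
Conditions: TBSCl, imidazole, DMF, rt
Reagents that add atoms: tert-butyldimethylsilyl chloride CC(C)(C)[Si](C)(C)Cl
Why: Silylation of the neopentylic primary alcohol (silyl ether protection) blocks C20–OH before C6 is taken to the aldehyde level, where a free C20 hydroxyl would close an internal acetal.

Step 13
Reactants: 22 silyl ether lactone
Product: 24 C6 methyl acetal with free C1 hydroxyl, via C6 lactol 23 (not isolated)
Conditions: i-Bu2AlH (6 equiv), CH2Cl2, −78 °C; potassium sodium tartrate (aq); then MeOH, PPTS (cat.), 0 °C → rt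
Reagents that add atoms: methanol CO
Why: i-Bu2AlH at −78 °C stops at the lactol (partial reduction of a lactone) and cleaves the camphanate reductively, and acid-catalysed acetal formation in methanol then fixes C6 as the methyl acetal, the C1 hydroxyl being trans to C6 across C10 and unable to reach it.

Step 14
Reactants: 24 methyl acetal alcohol
Product: 25 1,20-bis(tert-butyldimethylsilyl) ether
Conditions: TBSOTf, 2,6-lutidine, CH2Cl2, −78 → 0 °C
Reagents that add atoms: tert-butyldimethylsilyl triflate CC(C)(C)[Si](C)(C)OS(=O)(=O)C(F)(F)F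
Why: The silyl triflate silylates the hindered secondary C1 alcohol (silyl ether protection) that would otherwise add to the palladium-activated allyl group in the next step.

Step 15
Reactants: 25 bis-silyl ether
Product: 26 C11 methyl ketone (2-oxopropyl group on C10)
Conditions: PdCl2 (10 mol %), Cu(OAc)2 (20 mol %), O2 (1 atm), DMA/H2O (7:1), rt
Reagents that add atoms: water O
Why: Wacker–Tsuji oxidation turns the monosubstituted alkene into the methyl ketone with Markovnikov selectivity while the hindered ring alkene is inert, and Cu(OAc)2 as co-oxidant keeps the medium too weakly acidic to cleave the acetal or the silyl ethers.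

Step 16
Reactants: 26 methyl ketone
Product: 27 ring A saturated methyl ketone
Conditions: H2 (1 atm), Pd/C, EtOAc, rt
Reagents that add atoms: none
Why: Heterogeneous catalytic hydrogenation saturates the remaining cis-disubstituted C2=C3 bond without creating a stereocentre and without touching the ketone.

Step 17
Reactants: 27 saturated methyl ketone
Product: 30 vinyl ketone (2-oxobut-3-enyl group on C10), via Mannich base 28 (not isolated), via trimethylammonium iodide 29 (not isolated)
Conditions: LiN(i-Pr)2, THF, −78 °C; CH2=NMe2+ I−, −78 °C → rt; then MeI, CH2Cl2, rt; then NaHCO3 (aq), rt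
Reagents that add atoms: N,N-dimethylmethyleneiminium iodide C=[N+](C)C.[I-]
Why: Kinetic deprotonation takes the methyl protons (the C9 methylene is neopentylic), the Mannich reaction with the iminium salt adds C13, and quaternisation followed by base-induced elimination (Hofmann-type) gives the vinyl ketone.

Step 18
Reactants: 30 vinyl ketone
Product: 31 vinyl ketone with free C20 hydroxyl
Conditions: HF·pyridine, pyridine, THF, 0 °C
Reagents that add atoms: none
Why: HF·pyridine buffered with pyridine cleaves the primary silyl ether selectively (fluoride desilylation), the secondary C1 ether next to the quaternary C10 being much slower.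

Step 19
Reactants: 32 diethyl malonate; 33 2,3-dibromopropene
Product: 34 diethyl 2-(2-bromoallyl)malonate
Conditions: NaH, THF, 0 °C → rt (32 in excess)
Reagents that add atoms: none
Why: Malonic ester alkylation: the sodium enolate displaces the allylic bromide of 2,3-dibromopropene by SN2 while the vinylic bromide is inert.

Step 20
Reactants: 34 diethyl 2-(2-bromoallyl)malonate
Product: 36 2-(2-bromoallyl)acrylic acid, via 2-(2-bromoallyl)malonic acid 35 (not isolated)
Conditions: KOH, EtOH/H2O, rt; HCl; then (CH2O)n, Et2NH, EtOAc, reflux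
Reagents that add atoms: formaldehyde (as paraformaldehyde) C=O
Why: Saponification followed by Mannich-type decarboxylative methylenation of the malonic acid with formaldehyde and a secondary amine is the standard route to 2-substituted acrylic acids.

Step 21
Reactants: 31 C20 alcohol; 36 2-(2-bromoallyl)acrylic acid
Product: 38 C20 2-(2-bromoallyl)acrylate of the vinyl ketone, via acid chloride 37 (not isolated)
Conditions: 36, (COCl)2, DMF (cat.), CH2Cl2, 0 °C; then 31, Et3N, DMAP (cat.), CH2Cl2, −20 → 0 °C
Reagents that add atoms: none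
Why: Acylation of the neopentylic C20 alcohol by the acid chloride (esterification) installs the dienophile and its bromoallyl arm, the only hydroxyl in 31 being the one at C20.

Step 22
Reactants: 38 acrylate vinyl ketone
Product: 40 second cycloadduct (spiro δ-lactone fused to ring C; C11 silyl enol ether with C11=C12; C8 bears the 2-bromoallyl group), via (Z)-2-silyloxydiene 39 (not isolated)
Conditions: TBSOTf, Et3N, CH2Cl2, −78 → 0 °C; then toluene, BHT, 170 °C (sealed tube)
Reagents that add atoms: tert-butyldimethylsilyl triflate CC(C)(C)[Si](C)(C)OS(=O)(=O)C(F)(F)F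
Why: Soft enolisation toward C9 gives the (Z)-2-silyloxydiene (C10 cis to the silyloxy group), and the thermal intramolecular Diels–Alder reaction through the four-atom ester tether forms C8–C9 and C13–C14 and closes ring C and the δ-lactone, a mode known for 2-silyloxydienes tethered to acrylates, with the tether overriding the usual regiochemistry, the lactone carbonyl endo (cis ring fusion, bromoallyl group exo, so H9 and C15 cis) and attack on the diene face that lets C5 eclipse H9 and keeps C1 away from the dienophile (least allylic strain about C9–C10), which sets C8 and C9 as in the target.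

Step 23
Reactants: 40 silyl enol ether
Product: 41 C11 enone (C12=C13)
Conditions: Pd(OAc)2 (1.1 equiv), MeCN, rt → 40 °C
Reagents that add atoms: none
Why: Saegusa–Ito oxidation: the palladium enolate formed at C12 can undergo β-hydride elimination only toward C13, which gives the C11 enone with C12=C13.

Step 24
Reactants: 41 bromoallyl enone
Product: 42 bicyclo[3.2.1]octane ketone (16-methylene; C15 CH2; C11 ketone)
Conditions: Bu3SnH, AIBN (cat.), toluene, 90 °C
Reagents that add atoms: none
Why: Tin-hydride-mediated 5-exo cyclisation of the vinyl radical onto the enone β-carbon C13 closes ring D, the two-carbon bridge can only span C8 and C13 on one face of ring C so C13 is fixed, and the stabilised C12 radical is reduced to CH2.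

Step 25
Reactants: 42 methyl acetal ketone
Product: 43 C6 lactol
Conditions: HCl (1 M aq), THF, rt
Reagents that add atoms: water O
Why: Aqueous acid hydrolysis of the five-membered methyl acetal gives the lactol while the hindered secondary silyl ether, the lactone and the exocyclic alkene survive the mild conditions.

Step 26
Reactants: 43 lactol
Product: 44 C6 acetate (acetoxy group trans to C10 on C5)
Conditions: Ac2O, Et3N, DMAP (cat.), CH2Cl2, 0 °C
Reagents that add atoms: acetic anhydride CC(=O)OC(C)=O
Why: Acylation of the lactol (anomeric esterification) captures the equilibrating hemiacetal from its convex face, trans to C10 on C5, which is the C6 configuration of the target.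

Step 27
Reactants: 44 acetate ketone
Product: 45 C11 alcohol (hydroxyl on the face away from the C15–C16 bridge)
Conditions: NaBH4, CeCl3·7H2O, MeOH/THF, −78 °C
Reagents that add atoms: none
Why: Luche reduction: the underside of the C11 carbonyl is covered by the axial C10 and ring A, so the small hydride should enter from the side of the two-carbon bridge and give the equatorial alcohol with the C11 configuration of the target, and the low temperature spares the acetal acetate.

Step 28
Reactants: 45 C11 alcohol
Product: 46 C15 allylic alcohol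
Conditions: SeO2 (0.5 equiv), t-BuOOH, CH2Cl2, rt
Reagents that add atoms: tert-butyl hydroperoxide CC(C)(C)OO
Why: SeO2 allylic oxidation (ene reaction then [2,3]-shift) can only use the C15 hydrogens because the other allylic position, C13, is a bridgehead, and the exocyclic alkene is restored.

Step 29
Reactants: 46 C15 allylic alcohol
Product: 47 1-O-silyl derivative of the target (16-methylene-15-ketone)
Conditions: MnO2, CH2Cl2, rt
Reagents that add atoms: none
Why: MnO2 oxidises the allylic C15 alcohol selectively to the enone and leaves the saturated, hindered C11 alcohol untouched.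

Step 30
Reactants: 47 1-O-silyl derivative of the target
Product: 48 target
Conditions: HF·pyridine, THF, 0 °C → rt
Reagents that add atoms: none
Why: Fluoride desilylation with HF·pyridine frees the C1 hydroxyl under acidic, non-nucleophilic conditions that the exo-methylene ketone, the lactone and the acetal acetate tolerate.

**Compound list**

1 | propargyl alcohol | C#CCO | starting material
2 | cyclic alkenylmagnesium alkoxide (4-methyl-2,5-dihydro-1,2-oxamagnesole) | CC1=C[Mg]OC1 | intermediate
3 | (Z)-3-iodo-2-methylprop-2-en-1-ol | OC/C(C)=C\I | intermediate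
4 | (Z)-1-(tert-butyldimethylsilyloxy)-3-iodo-2-methylprop-2-ene | CC(C)(C)[Si](C)(C)OC/C(C)=C\I | intermediate
5 | ethynylmagnesium bromide | C#C[Mg]Br | starting material
6 | (Z)-5-(tert-butyldimethylsilyloxy)-4-methylpent-3-en-1-yne | CC(C)(C)[Si](C)(C)OC/C(C)=C\C#C | intermediate
7 | pinacol (1E,3Z)-5-(tert-butyldimethylsilyloxy)-4-methylpenta-1,3-dienylboronate | CC(C)(C)[Si](C)(C)OC/C(C)=C\C=C\B1OC(C)(C)C(C)(C)O1 | intermediate
8 | potassium (1E,3Z)-[5-(tert-butyldimethylsilyloxy)-4-methylpenta-1,3-dienyl]trifluoroborate | CC(C)(C)[Si](C)(C)OC/C(C)=C\C=C\[B-](F)(F)F.[K+] | intermediate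
9 | (1S)-(−)-camphanic acid, (1S,4R)-4,7,7-trimethyl-3-oxo-2-oxabicyclo[2.2.1]heptane-1-carboxylic acid | OC(=O)[C@@]12CC[C@@](C)(C(=O)O1)C2(C)C | starting material
10 | (1E,3Z)-5-(tert-butyldimethylsilyloxy)-4-methylpenta-1,3-dienyl (1S)-camphanate | CC(C)(C)[Si](C)(C)OC/C(C)=C\C=C\OC(=O)[C@@]12CC[C@@](C)(C(=O)O1)C2(C)C | intermediate
11 | (1E,3Z)-5-hydroxy-4-methylpenta-1,3-dienyl (1S)-camphanate | OC/C(C)=C\C=C\OC(=O)[C@@]12CC[C@@](C)(C(=O)O1)C2(C)C | intermediate
12 | di-tert-butyl acetylenedicarboxylate | CC(C)(C)OC(=O)C#CC(=O)OC(C)(C)C | starting material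
13 | allylmagnesium bromide | C=CC[Mg]Br | starting material
14 | alkenylcopper adduct (copper cis to allyl) | C=CC/C(C(=O)OC(C)(C)C)=C(\[Cu])C(=O)OC(C)(C)C | intermediate
15 | di-tert-butyl (Z)-2-allylbut-2-enedioate | C=CC/C(C(=O)OC(C)(C)C)=C/C(=O)OC(C)(C)C | intermediate
16 | (Z)-2-allylbut-2-enedioic acid | C=CC/C(C(=O)O)=C/C(=O)O | intermediate
17 | 2-allylmaleic anhydride | C=CCC1=CC(=O)OC1=O | intermediate
18 | hydrogen maleate, precursor of the key step: (Z)-2-allylbut-2-enedioic acid 4-[(2Z,4E)-2-methyl-5-((1S)-camphanoyloxy)penta-2,4-dienyl] ester | C=CC/C(C(=O)O)=C/C(=O)OC/C(C)=C\C=C\OC(=O)[C@@]12CC[C@@](C)(C(=O)O1)C2(C)C | intermediate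
19 | ring A cycloadduct acid: cyclohex-2-ene cis-fused at C4–C5 to the C19–O–C6 γ-lactone; C10 bears allyl and CO2H (C20, cis to C6); C1 camphanoyloxy cis to the C4 methyl | C=CC[C@]1(C(=O)O)[C@H](OC(=O)[C@@]34CC[C@@](C)(C(=O)O3)C4(C)C)C=C[C@@]2(C)COC(=O)[C@H]21 | intermediate
20 | acid chloride of 19 | C=CC[C@]1(C(Cl)=O)[C@H](OC(=O)[C@@]34CC[C@@](C)(C(=O)O3)C4(C)C)C=C[C@@]2(C)COC(=O)[C@H]21 | intermediate
21 | C20 alcohol (CH2OH on C10) | C=CC[C@]1(CO)[C@H](OC(=O)[C@@]34CC[C@@](C)(C(=O)O3)C4(C)C)C=C[C@@]2(C)COC(=O)[C@H]21 | intermediate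
22 | C20 tert-butyldimethylsilyl ether of 21 | C=CC[C@]1(CO[Si](C)(C)C(C)(C)C)[C@H](OC(=O)[C@@]34CC[C@@](C)(C(=O)O3)C4(C)C)C=C[C@@]2(C)COC(=O)[C@H]21 | intermediate
23 | C6 lactol with free C1 hydroxyl (C6 epimers) | C=CC[C@]1(CO[Si](C)(C)C(C)(C)C)[C@H](O)C=C[C@@]2(C)COC(O)[C@H]21 | intermediate
24 | C6 methyl acetal with free C1 hydroxyl (C6 epimers) | C=CC[C@]1(CO[Si](C)(C)C(C)(C)C)[C@H](O)C=C[C@@]2(C)COC(OC)[C@H]21 | intermediate
25 | 1,20-bis(tert-butyldimethylsilyl) ether of the methyl acetal | C=CC[C@]1(CO[Si](C)(C)C(C)(C)C)[C@H](O[Si](C)(C)C(C)(C)C)C=C[C@@]2(C)COC(OC)[C@H]21 | intermediate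
26 | C11 methyl ketone (2-oxopropyl on C10) | CC(=O)C[C@]1(CO[Si](C)(C)C(C)(C)C)[C@H](O[Si](C)(C)C(C)(C)C)C=C[C@@]2(C)COC(OC)[C@H]21 | intermediate
27 | ring A saturated methyl ketone | CC(=O)C[C@]1(CO[Si](C)(C)C(C)(C)C)[C@H](O[Si](C)(C)C(C)(C)C)CC[C@@]2(C)COC(OC)[C@H]21 | intermediate
28 | Mannich base (4-dimethylamino-2-oxobutyl on C10) | CN(C)CCC(=O)C[C@]1(CO[Si](C)(C)C(C)(C)C)[C@H](O[Si](C)(C)C(C)(C)C)CC[C@@]2(C)COC(OC)[C@H]21 | intermediate
29 | trimethylammonium iodide of 28 | C[N+](C)(C)CCC(=O)C[C@]1(CO[Si](C)(C)C(C)(C)C)[C@H](O[Si](C)(C)C(C)(C)C)CC[C@@]2(C)COC(OC)[C@H]21.[I-] | intermediate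
30 | vinyl ketone (2-oxobut-3-enyl on C10) | C=CC(=O)C[C@]1(CO[Si](C)(C)C(C)(C)C)[C@H](O[Si](C)(C)C(C)(C)C)CC[C@@]2(C)COC(OC)[C@H]21 | intermediate
31 | vinyl ketone with free C20 hydroxyl | C=CC(=O)C[C@]1(CO)[C@H](O[Si](C)(C)C(C)(C)C)CC[C@@]2(C)COC(OC)[C@H]21 | intermediate
32 | diethyl malonate | CCOC(=O)CC(=O)OCC | starting material
33 | 2,3-dibromopropene | C=C(Br)CBr | starting material
34 | diethyl 2-(2-bromoallyl)malonate | CCOC(=O)C(CC(Br)=C)C(=O)OCC | intermediate
35 | 2-(2-bromoallyl)malonic acid | OC(=O)C(CC(Br)=C)C(=O)O | intermediate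
36 | 2-(2-bromoallyl)acrylic acid | C=C(CC(Br)=C)C(=O)O | intermediate
37 | 2-(2-bromoallyl)acryloyl chloride | C=C(CC(Br)=C)C(Cl)=O | intermediate
38 | C20 2-(2-bromoallyl)acrylate of vinyl ketone 31 | C=CC(=O)C[C@]1(COC(=O)C(=C)CC(Br)=C)[C@H](O[Si](C)(C)C(C)(C)C)CC[C@@]2(C)COC(OC)[C@H]21 | intermediate
39 | (Z)-2-silyloxydiene (C9=C11(OTBS)–C12=C13; C10 cis to the silyloxy group) | C=C/C(O[Si](C)(C)C(C)(C)C)=C/[C@]1(COC(=O)C(=C)CC(Br)=C)[C@H](O[Si](C)(C)C(C)(C)C)CC[C@@]2(C)COC(OC)[C@H]21 | intermediate
40 | second cycloadduct: spiro δ-lactone (C20–O–C7) cis-fused to ring C; C11 silyl enol ether; C8 bears 2-bromoallyl cis to H9 | C=C(Br)C[C@]23CCC=C(O[Si](C)(C)C(C)(C)C)[C@H]2[C@]1(COC3=O)[C@H](O[Si](C)(C)C(C)(C)C)CC[C@@]2(C)COC(OC)[C@H]21 | intermediate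
41 | C11 enone (C12=C13) | C=C(Br)C[C@]23CC=CC(=O)[C@H]2[C@]1(COC3=O)[C@H](O[Si](C)(C)C(C)(C)C)CC[C@@]2(C)COC(OC)[C@H]21 | intermediate
42 | bicyclo[3.2.1]octane ketone (16-methylene, C11 ketone, C6 methyl acetal) | C=C1C[C@]23C[C@H]1CC(=O)[C@H]2[C@]1(COC3=O)[C@H](O[Si](C)(C)C(C)(C)C)CC[C@@]2(C)COC(OC)[C@H]21 | intermediate
43 | C6 lactol of 42 | C=C1C[C@]23C[C@H]1CC(=O)[C@H]2[C@]1(COC3=O)[C@H](O[Si](C)(C)C(C)(C)C)CC[C@@]2(C)COC(O)[C@H]21 | intermediate
44 | C6 acetate, C11 ketone | C=C1C[C@]23C[C@H]1CC(=O)[C@H]2[C@]1(COC3=O)[C@H](O[Si](C)(C)C(C)(C)C)CC[C@@]2(C)CO[C@H](OC(C)=O)[C@H]21 | intermediate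
45 | C11 alcohol | C=C1C[C@]23C[C@H]1C[C@@H](O)[C@H]2[C@]1(COC3=O)[C@H](O[Si](C)(C)C(C)(C)C)CC[C@@]2(C)CO[C@H](OC(C)=O)[C@H]21 | intermediate
46 | C15 allylic alcohol (C15 epimers) | C=C1C(O)[C@]23C[C@H]1C[C@@H](O)[C@H]2[C@]1(COC3=O)[C@H](O[Si](C)(C)C(C)(C)C)CC[C@@]2(C)CO[C@H](OC(C)=O)[C@H]21 | intermediate
47 | 1-O-(tert-butyldimethylsilyl) derivative of the target | C=C1C(=O)[C@]23C[C@H]1C[C@@H](O)[C@H]2[C@]1(COC3=O)[C@H](O[Si](C)(C)C(C)(C)C)CC[C@@]2(C)CO[C@H](OC(C)=O)[C@H]21 | intermediate
48 | target | C=C1C(=O)[C@]23C[C@H]1C[C@@H](O)[C@H]2[C@]1(COC3=O)[C@H](O)CC[C@@]2(C)CO[C@H](OC(C)=O)[C@H]21 | target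

**Totals**

Total step count: 30. Longest linear sequence: 26 steps (from 1 through steps 1–6, 9–18 and 21–30).

**Steps most likely to fail**

Step 10. At the temperature the (Z)-diene needs, the [1,5]-hydrogen shift from C19 to C1 or the reversion of the hydrogen maleate to 17 and 11 may run ahead of the cycloaddition, and the remote camphanoyl group may give no facial bias, so that half of the material ends as the unwanted diastereomer. The fallback sets out from 18. The acid is turned into the allyl ester F3 (allyl bromide, KHCO3, DMF). This cis-diester is cyclised with Et2AlCl in CH2Cl2 at −40 to 0 °C, where a Lewis acid bound to both ester carbonyls should lower the barrier well below that of the hydrogen shift and hold the dienophile in one conformation, to give the allyl ester cycloadduct F4 (diastereomers separated as before). The acid is released with Pd(PPh3)4 and morpholine, and the route is rejoined at 19.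

Step 5. Protodeboronation or oxidative homocoupling of the dienyl borate may outrun C–O bond formation with the hindered tertiary acid, or the copper–oxygen medium may erode the diene geometry. The fallback sets out from 6. Hydroboration with dicyclohexylborane and oxidation with NaBO3 give the β,γ-unsaturated aldehyde F1. Deprotonation with KOt-Bu in THF at −78 °C gives the potassium dienolate F2, which is O-acylated with (1S)-camphanoyl chloride, a known way to 1-acyloxydienes. The (1E,3Z) ester is separated from any (1Z) isomer and is compound 10, where the route is rejoined.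

Step 27. Both faces of the C11 carbonyl are hindered (the two-carbon bridge on one side, the axial C10 with ring A on the other), so hydride may enter from the lactone side and give the axial 11-epimer, or methoxide may cleave the acetal acetate. The fallback sets out from 42, before the acetate is in place. The ketone is reduced by electron transfer with SmI2 in THF/MeOH, which lets the ketyl equilibrate and should give the more stable equatorial alcohol F5. Silylation (TBSOTf, 2,6-lutidine) gives the bis-silyl ether F6, acid hydrolysis gives the lactol F7, and acetylation gives the acetate F8. Oxidation with SeO2/t-BuOOH gives the C15 alcohol F9, and Dess–Martin periodinane gives the enone F10. HF·pyridine removes both silyl ethers, and the route is rejoined at 48.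

**Further compounds**

F1 | step 5 | (Z)-5-(tert-butyldimethylsilyloxy)-4-methylpent-3-enal | O=CC/C=C(C)\CO[Si](C)(C)C(C)(C)C
F2 | step 5 | potassium (1E,3Z)-5-(tert-butyldimethylsilyloxy)-4-methylpenta-1,3-dien-1-olate | [K+].[O-]/C=C/C=C(C)\CO[Si](C)(C)C(C)(C)C
F3 | step 10 | allyl ester of hydrogen maleate 18 | C=CC/C(C(=O)OCC=C)=C/C(=O)OC/C(C)=C\C=C\OC(=O)[C@@]12CC[C@@](C)(C(=O)O1)C2(C)C
F4 | step 10 | allyl ester of cycloadduct acid 19 | C=CC[C@]1(C(=O)OCC=C)[C@H](OC(=O)[C@@]34CC[C@@](C)(C(=O)O3)C4(C)C)C=C[C@@]2(C)COC(=O)[C@H]21
F5 | step 27 | C11 alcohol of 42 (C6 methyl acetal) | C=C1C[C@]23C[C@H]1C[C@@H](O)[C@H]2[C@]1(COC3=O)[C@H](O[Si](C)(C)C(C)(C)C)CC[C@@]2(C)COC(OC)[C@H]21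
F6 | step 27 | 1,11-bis(tert-butyldimethylsilyl) ether of F5 | C=C1C[C@]23C[C@H]1C[C@@H](O[Si](C)(C)C(C)(C)C)[C@H]2[C@]1(COC3=O)[C@H](O[Si](C)(C)C(C)(C)C)CC[C@@]2(C)COC(OC)[C@H]21
F7 | step 27 | C6 lactol of F6 | C=C1C[C@]23C[C@H]1C[C@@H](O[Si](C)(C)C(C)(C)C)[C@H]2[C@]1(COC3=O)[C@H](O[Si](C)(C)C(C)(C)C)CC[C@@]2(C)COC(O)[C@H]21
F8 | step 27 | C6 acetate of F7 | C=C1C[C@]23C[C@H]1C[C@@H](O[Si](C)(C)C(C)(C)C)[C@H]2[C@]1(COC3=O)[C@H](O[Si](C)(C)C(C)(C)C)CC[C@@]2(C)CO[C@H](OC(C)=O)[C@H]21
F9 | step 27 | C15 allylic alcohol of F8 | C=C1C(O)[C@]23C[C@H]1C[C@@H](O[Si](C)(C)C(C)(C)C)[C@H]2[C@]1(COC3=O)[C@H](O[Si](C)(C)C(C)(C)C)CC[C@@]2(C)CO[C@H](OC(C)=O)[C@H]21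
F10 | step 27 | 1,11-bis-O-(tert-butyldimethylsilyl) derivative of the target | C=C1C(=O)[C@]23C[C@H]1C[C@@H](O[Si](C)(C)C(C)(C)C)[C@H]2[C@]1(COC3=O)[C@H](O[Si](C)(C)C(C)(C)C)CC[C@@]2(C)CO[C@H](OC(C)=O)[C@H]21
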